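The target is disconnected at the trisubstituted C3=C4 alkene of its 4-methylcyclohex-3-enyl ring (the CH= carbon C3 and the methyl-bearing carbon C4), the one ring bond whose scission leaves an acyclic 1,7-diene. Ring-closing olefin metathesis of a tertiary dienyl benzoate, which carries an allyl and a 3-methylbut-3-enyl arm on the ester-bearing quaternary carbon, closes the six-membered ring and creates the endocyclic alkene in one operation late in a convergent route. The quaternary stereocenter is set earlier by Sharpless epoxidation of 2-isopropylallyl alcohol and two successive epoxide openings. The diprenylated aroyl fragment comes from a double Suzuki–Miyaura coupling.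

Key step: step 10

Remark: the Grignard reagents, the prenylboronate and the dibromo ester used below are taken to be commercial; the quaternary ring carbon of the target is R.

Step 1
Reactants: 1 prop-2-yn-1-ol; 2 isopropylmagnesium chloride
Product: 3 3-methyl-2-methylidenebutan-1-ol
Conditions: 2 (2.5 equiv), CuBr·SMe2 (10 mol%), THF, −20 °C → rt; aq. NH4Cl
Reagents that add atoms: none
Why: Copper-catalysed anti-carbomagnesiation of the propargylic alkoxide should place the isopropyl group on the internal alkyne carbon through a five-membered alkenylmagnesium chelate that is protonated on work-up; no stereocenter is formed.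

Step 2
Reactants: 3 3-methyl-2-methylidenebutan-1-ol
Product: 4 [(2S)-2-(propan-2-yl)oxiran-2-yl]methanol
Conditions: Ti(OiPr)4 (10 mol%), L-(+)-diethyl tartrate (12 mol%), t-BuOOH (2 equiv), 4 Å MS, CH2Cl2, −20 °C
Reagents that add atoms: tert-butyl hydroperoxide, CC(C)(C)OO
Why: Sharpless asymmetric epoxidation, in which the titanium L-(+)-tartrate complex should deliver oxygen to one enantiotopic face of the 1,1-disubstituted allylic alcohol (reagent control) and so set the quaternary carbon as S, a branched 2-substituent being a favourable case for this reaction.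

Step 3
Reactants: 4 [(2S)-2-(propan-2-yl)oxiran-2-yl]methanol; 5 (2-methylprop-2-en-1-yl)magnesium chloride
Product: 6 (2S)-5-methyl-2-(propan-2-yl)hex-5-ene-1,2-diol
Conditions: 5 (3 equiv), CuBr·SMe2 (10 mol%), THF, −30 → 0 °C; aq. NH4Cl
Reagents that add atoms: none
Why: Copper-catalysed SN2 opening of the 2,2-disubstituted epoxide by the allylic Grignard reagent should occur at the unsubstituted ring CH2, so the C–O bond of the quaternary stereocenter is untouched and its configuration is kept (one equivalent of reagent is spent on the hydroxyl group).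

Step 4
Reactants: 6 (2S)-5-methyl-2-(propan-2-yl)hex-5-ene-1,2-diol
Product: 8 (2S)-2-(3-methylbut-3-en-1-yl)-2-(propan-2-yl)oxirane, via primary tosylate 7 (not isolated)
Conditions: NaH (2.5 equiv), 1-(p-toluenesulfonyl)imidazole (1.1 equiv), THF, 0 °C → rt
Reagents that add atoms: none
Why: Selective sulfonylation of the primary alkoxide followed by intramolecular Williamson displacement by the tertiary alkoxide (3-exo-tet) should give the terminal epoxide, the stereocenter keeping its C–O bond and its configuration.

Step 5
Reactants: 8 (2S)-2-(3-methylbut-3-en-1-yl)-2-(propan-2-yl)oxirane; 9 vinylmagnesium bromide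
Product: 10 (4R)-7-methyl-4-(propan-2-yl)octa-1,7-dien-4-ol
Conditions: 9 (3 equiv), CuBr·SMe2 (15 mol%), THF, −30 → 0 °C; aq. NH4Cl
Reagents that add atoms: none
Why: Copper-catalysed SN2 opening of the terminal epoxide at its CH2 group by the vinyl Grignard reagent should turn that carbon into the allyl arm without touching the stereocenter, whose descriptor changes from S to R only because the CIP ranks of its substituents change.

Step 6
Reactants: 11 methyl 3,5-dibromo-4-hydroxybenzoate; 12 4,4,5,5-tetramethyl-2-(3-methylbut-2-en-1-yl)-1,3,2-dioxaborolane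
Product: 14 4-hydroxy-3,5-bis(3-methylbut-2-en-1-yl)benzoic acid, via methyl ester 13 (not isolated)
Conditions: 12 (3 equiv), PdCl2(IPent)(3-chloropyridine) (4 mol%; IPent = 1,3-bis[2,6-di(pentan-3-yl)phenyl]imidazol-2-ylidene), 5 M aq. KOH, THF, 70 °C; then MeOH, more KOH, 70 °C; citric acid work-up
Reagents that add atoms: potassium hydroxide, [K+].[OH-]
Why: Double Suzuki–Miyaura coupling of the allylboronate under a bulky N-heterocyclic carbene palladium catalyst, a system in which reductive elimination at the unsubstituted allyl terminus should give the linear prenyl arene, followed in the same flask by saponification of the methyl ester; no stereocenter.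

Step 7
Reactants: 14 4-hydroxy-3,5-bis(3-methylbut-2-en-1-yl)benzoic acid
Product: 15 tert-butyldimethylsilyl 4-[(tert-butyldimethylsilyl)oxy]-3,5-bis(3-methylbut-2-en-1-yl)benzoate
Conditions: TBSCl (2.5 equiv), imidazole (5 equiv), DMF, rt → 40 °C
Reagents that add atoms: tert-butyldimethylsilyl chloride, CC(C)(C)[Si](C)(C)Cl
Why: Imidazole-promoted silylation should convert the acid into its silyl ester and the hindered phenol into its silyl ether, which masks the phenol for the acylation; no stereocenter.

Step 8
Reactants: 15 tert-butyldimethylsilyl 4-[(tert-butyldimethylsilyl)oxy]-3,5-bis(3-methylbut-2-en-1-yl)benzoate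
Product: 16 4-[(tert-butyldimethylsilyl)oxy]-3,5-bis(3-methylbut-2-en-1-yl)benzoyl chloride
Conditions: (COCl)2 (1.2 equiv), DMF (cat.), CH2Cl2, 0 °C → rt; evaporation
Reagents that add atoms: oxalyl chloride, O=C(Cl)C(Cl)=O
Why: Conversion of a silyl ester into the acid chloride by the chloroiminium (Vilsmeier) species from oxalyl chloride and catalytic DMF releases TBSCl in place of HCl and should therefore spare the prenyl groups and the aryl silyl ether.

Step 9
Reactants: 10 (4R)-7-methyl-4-(propan-2-yl)octa-1,7-dien-4-ol; 16 4-[(tert-butyldimethylsilyl)oxy]-3,5-bis(3-methylbut-2-en-1-yl)benzoyl chloride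
Product: 18 (4R)-7-methyl-4-(propan-2-yl)octa-1,7-dien-4-yl 4-[(tert-butyldimethylsilyl)oxy]-3,5-bis(3-methylbut-2-en-1-yl)benzoate, via lithium alkoxide 17 (not isolated)
Conditions: n-BuLi (1.0 equiv), THF, −78 °C; then 16 (1.1 equiv), −78 °C → rt
Reagents that add atoms: none
Why: O-Acylation of a lithium tertiary alkoxide by an aroyl chloride (addition–elimination) should succeed because the carbonyl group has only ring CH positions beside it and the phenol is masked; the stereocenter keeps its C–O bond.

Step 10
Reactants: 18 (4R)-7-methyl-4-(propan-2-yl)octa-1,7-dien-4-yl 4-[(tert-butyldimethylsilyl)oxy]-3,5-bis(3-methylbut-2-en-1-yl)benzoate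
Product: 19 (1R)-4-methyl-1-(propan-2-yl)cyclohex-3-en-1-yl 4-[(tert-butyldimethylsilyl)oxy]-3,5-bis(3-methylbut-2-en-1-yl)benzoate
Conditions: second-generation Grubbs catalyst RuCl2(=CHPh)(H2IMes)(PCy3) (5 mol%), CH2Cl2 (5 mM), 40 °C, argon purge
Reagents that add atoms: none
Why: Ring-closing olefin metathesis by the metallacyclobutane mechanism: the ruthenium benzylidene initiates at the monosubstituted allyl terminus, the new alkylidene adds intramolecularly to the 1,1-disubstituted isopropenyl group, and cycloreversion releases the ring alkene and a ruthenium methylidene with loss of ethene. The closest known reaction type is the closure of 1,7-dienes with one geminally disubstituted terminus to 1-methylcyclohexenes by second-generation ruthenium carbenes. The six-membered carbocycle is closed by forming the C3=C4 double bond between the former CH=CH2 carbon and the former C(CH3)=CH2 carbon, helped by the gem-disubstituent effect of the fully substituted carbinol carbon in the tether. No stereocenter is created; the quaternary carbon set in step 2 lies outside the reacting atoms and keeps its R configuration. The step needs chemoselectivity for the two terminal alkenes over the two prenyl groups: these trisubstituted, dimethyl-capped alkenes react much more slowly with ruthenium carbenes, any ring they could close with the diene arms would be a strained macrocycle, and high dilution with removal of ethene should suppress cross-metathesis and ethenolysis.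

Step 11
Reactants: 19 (1R)-4-methyl-1-(propan-2-yl)cyclohex-3-en-1-yl 4-[(tert-butyldimethylsilyl)oxy]-3,5-bis(3-methylbut-2-en-1-yl)benzoate
Product: 20 (1R)-4-methyl-1-(propan-2-yl)cyclohex-3-en-1-yl 4-hydroxy-3,5-bis(3-methylbut-2-en-1-yl)benzoate
Conditions: Bu4NF (1.1 equiv), AcOH (1.2 equiv), THF, 0 °C
Reagents that add atoms: none
Why: Fluoride-induced cleavage of the aryl silyl ether, buffered with acetic acid so that the phenoxide is protonated at once, should leave the hindered tertiary benzoate, the alkenes and the stereocenter untouched.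

Compound list
1 | prop-2-yn-1-ol | C#CCO | starting material
2 | isopropylmagnesium chloride | CC(C)[Mg]Cl | starting material
3 | 3-methyl-2-methylidenebutan-1-ol | C=C(CO)C(C)C | intermediate
4 | [(2S)-2-(propan-2-yl)oxiran-2-yl]methanol | OC[C@@]1(C(C)C)CO1 | intermediate
5 | (2-methylprop-2-en-1-yl)magnesium chloride | C=C(C)C[Mg]Cl | starting material
6 | (2S)-5-methyl-2-(propan-2-yl)hex-5-ene-1,2-diol | OC[C@@](O)(C(C)C)CCC(C)=C | intermediate
7 | (2S)-2-hydroxy-5-methyl-2-(propan-2-yl)hex-5-en-1-yl 4-methylbenzenesulfonate | Cc1ccc(cc1)S(=O)(=O)OC[C@@](O)(C(C)C)CCC(C)=C | intermediate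
8 | (2S)-2-(3-methylbut-3-en-1-yl)-2-(propan-2-yl)oxirane | C1[C@@](O1)(C(C)C)CCC(C)=C | intermediate
9 | vinylmagnesium bromide | C=C[Mg]Br | starting material
10 | (4R)-7-methyl-4-(propan-2-yl)octa-1,7-dien-4-ol | C=CC[C@@](O)(C(C)C)CCC(C)=C | intermediate
11 | methyl 3,5-dibromo-4-hydroxybenzoate | COC(=O)c1cc(Br)c(O)c(Br)c1 | starting material
12 | 4,4,5,5-tetramethyl-2-(3-methylbut-2-en-1-yl)-1,3,2-dioxaborolane | CC(C)=CCB1OC(C)(C)C(C)(C)O1 | starting material
13 | methyl 4-hydroxy-3,5-bis(3-methylbut-2-en-1-yl)benzoate | COC(=O)c1cc(CC=C(C)C)c(O)c(CC=C(C)C)c1 | intermediate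
14 | 4-hydroxy-3,5-bis(3-methylbut-2-en-1-yl)benzoic acid | OC(=O)c1cc(CC=C(C)C)c(O)c(CC=C(C)C)c1 | intermediate
15 | tert-butyldimethylsilyl 4-[(tert-butyldimethylsilyl)oxy]-3,5-bis(3-methylbut-2-en-1-yl)benzoate | CC(C)=CCc1cc(C(=O)O[Si](C)(C)C(C)(C)C)cc(CC=C(C)C)c1O[Si](C)(C)C(C)(C)C | intermediate
16 | 4-[(tert-butyldimethylsilyl)oxy]-3,5-bis(3-methylbut-2-en-1-yl)benzoyl chloride | CC(C)=CCc1cc(C(Cl)=O)cc(CC=C(C)C)c1O[Si](C)(C)C(C)(C)C | intermediate
17 | lithium (4R)-7-methyl-4-(propan-2-yl)octa-1,7-dien-4-olate | [Li]O[C@@](C(C)C)(CC=C)CCC(C)=C | intermediate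
18 | (4R)-7-methyl-4-(propan-2-yl)octa-1,7-dien-4-yl 4-[(tert-butyldimethylsilyl)oxy]-3,5-bis(3-methylbut-2-en-1-yl)benzoate | CC(C)=CCc1cc(C(=O)O[C@@](C(C)C)(CC=C)CCC(C)=C)cc(CC=C(C)C)c1O[Si](C)(C)C(C)(C)C | intermediate
19 | (1R)-4-methyl-1-(propan-2-yl)cyclohex-3-en-1-yl 4-[(tert-butyldimethylsilyl)oxy]-3,5-bis(3-methylbut-2-en-1-yl)benzoate | CC(C)=CCc1cc(C(=O)O[C@@]2(C(C)C)CC=C(C)CC2)cc(CC=C(C)C)c1O[Si](C)(C)C(C)(C)C | intermediate
20 | (1R)-4-methyl-1-(propan-2-yl)cyclohex-3-en-1-yl 4-hydroxy-3,5-bis(3-methylbut-2-en-1-yl)benzoate | CC(C)=CCc1cc(C(=O)O[C@@]2(C(C)C)CC=C(C)CC2)cc(CC=C(C)C)c1O | target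

Total steps: 11. Longest linear sequence: 8 steps (steps 1 to 5, then 9, 10 and 11).

Steps most likely to fail

Step 10. Metathesis may not stay confined to the two terminal alkenes: the ruthenium methylidene or the released ethene can engage the prenyl groups (ethenolysis to allyl groups, cross-metathesis between molecules), or the catalyst may decay before the bulky ester has cyclised. The fallback closes the ring before the ester is made. It sets out from dienol 10, which has no other alkene: the same catalyst in CH2Cl2 at 40 °C should give (1R)-4-methyl-1-(propan-2-yl)cyclohex-3-en-1-ol F1. Deprotonation with n-BuLi in THF at −78 °C gives lithium (1R)-4-methyl-1-(propan-2-yl)cyclohex-3-en-1-olate F2, and acylation with acid chloride 16 returns to the route at compound 19.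

Step 6. Part of the allyl unit may be transferred through its substituted terminus (1,1-dimethylallyl isomers), the allylboronate may protodeboronate, or the reaction may stall after the first coupling on the electron-rich phenoxide. The fallback separates C–C coupling from construction of the trisubstituted alkene. It sets out from dibromide 11: Suzuki–Miyaura coupling with the symmetrical 2-allyl-4,4,5,5-tetramethyl-1,3,2-dioxaborolane (Pd(PPh3)4, K2CO3, THF–H2O, 70 °C) should give methyl 4-hydroxy-3,5-di(prop-2-en-1-yl)benzoate F3. Cross-metathesis of both allyl groups with 2-methylbut-2-ene as solvent (second-generation Grubbs catalyst, 40 °C) returns to the route at compound 13, which is saponified as in step 6.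

Step 5. SN2 attack at the CH2 group beside the isopropyl-bearing quaternary carbon is slow, so magnesium halide may open the epoxide with bromide or rearrange it to the aldehyde before the vinyl group is delivered. The fallback uses a non-Lewis-acidic sp nucleophile and sets out from epoxide 8: lithium acetylide–ethylenediamine complex in DMSO at room temperature should open the ring at CH2 to give (4R)-7-methyl-4-(propan-2-yl)oct-7-en-1-yn-4-ol F4. Semi-hydrogenation of the terminal alkyne (H2, Pd/CaCO3 poisoned with Pb(OAc)2, quinoline, hexane) returns to the route at compound 10.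

Further compounds
F1 | step 10 | (1R)-4-methyl-1-(propan-2-yl)cyclohex-3-en-1-ol | O[C@@]1(C(C)C)CC=C(C)CC1
F2 | step 10 | lithium (1R)-4-methyl-1-(propan-2-yl)cyclohex-3-en-1-olate | [Li]O[C@@]1(C(C)C)CC=C(C)CC1
F3 | step 6 | methyl 4-hydroxy-3,5-di(prop-2-en-1-yl)benzoate | COC(=O)c1cc(CC=C)c(O)c(CC=C)c1
F4 | step 5 | (4R)-7-methyl-4-(propan-2-yl)oct-7-en-1-yn-4-ol | C#CC[C@@](O)(C(C)C)CCC(C)=C
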